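**Retrosynthetic overview**

1. The target is traced back, through phenolic ester methanolysis and a Heck coupling, to a bromo diol and from there to a trans methyl 2-aryl-5-bromo-2,3-dihydrobenzofuran-3-carboxylate.
2. Key disconnection: the dihydrofuran ring (O1–C2–C3–C3a–C7a) comes from the pyranone ring (O1–C2–C3–C4–C4a–C8a) of a (2R)-flavanone. An oxidative 1,2-shift of the aryl carbon from C4 to C3 contracts the ring and makes C4 the exocyclic carboxyl carbon.
3. Enabling feature: C3 of the dihydrofuran ring bears one oxygenated carbon (the CH2O group) and is bonded to the ring-fusion carbon C3a, which is ortho to O1. This 1,2-relation of aryl carbon and oxidised carbon across C3 is the imprint of an aryl shift in a chroman-4-one.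
4. The (2R)-flavanone comes from Rh-catalysed asymmetric 1,4-addition of an arylboronic acid to 6-bromo-8-methoxychromone, itself made from 2'-hydroxy-3'-methoxyacetophenone.
5. Ring order: both benzene rings are bought; the pyranone ring is formed in step 2, made stereogenic at C2 in step 4, and contracted to the dihydrofuran ring in step 5.

Key step: step 5

Assumption: the ligand antipode in step 4 is the one that delivers the 2R flavanone; its sense of induction is to be fixed by a test run on the parent chromone, and the other antipode is taken if the sense is opposite.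

**Route**

Step 1
Reactants: 1 1-(2-hydroxy-3-methoxyphenyl)ethan-1-one
Product: 2 1-(5-bromo-2-hydroxy-3-methoxyphenyl)ethan-1-one
Conditions: NBS, MeCN, 0 °C to rt
Reagents that add atoms: N-bromosuccinimide O=C1CCC(=O)N1Br
Why: Electrophilic aromatic bromination should go to C5, the only free position para to the phenol OH and also meta to the acetyl group; no stereocenter is formed.

Step 2
Reactants: 2 1-(5-bromo-2-hydroxy-3-methoxyphenyl)ethan-1-one
Product: 4 6-bromo-8-methoxy-4H-chromen-4-one, via enaminone 3 (not isolated)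
Conditions: DMF-DMA, toluene, 100 °C; then AcOH, reflux
Reagents that add atoms: N,N-dimethylformamide dimethyl acetal COC(OC)N(C)C
Why: Condensation of the methyl ketone with DMF-DMA gives the enaminone, and acid-mediated conjugate addition of the phenol with loss of dimethylamine closes the pyranone ring (enaminone chromone synthesis).

Step 3
Reactants: 5 (4-hydroxy-3-methoxyphenyl)boronic acid
Product: 6 [3-methoxy-4-(pivaloyloxy)phenyl]boronic acid
Conditions: PivCl, pyridine, CH2Cl2, 0 °C to rt; aq. NH4Cl work-up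
Reagents that add atoms: pivaloyl chloride CC(C)(C)C(Cl)=O
Why: O-acylation of the phenol (any B–O acylation is reversed on aqueous work-up) installs an acid-stable, electron-withdrawing ester that will protect the B ring in the key step.

Step 4
Reactants: 4 6-bromo-8-methoxy-4H-chromen-4-one; 6 [3-methoxy-4-(pivaloyloxy)phenyl]boronic acid
Product: 7 4-[(2R)-6-bromo-8-methoxy-4-oxochroman-2-yl]-2-methoxyphenyl pivalate
Conditions: [Rh(OH)(cod)]2 (cat.), MeO-F12-BIPHEP (cat., antipode giving 2R), toluene/H2O, 50 °C
Reagents that add atoms: none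
Why: Rh(I)-catalysed asymmetric 1,4-addition of an arylboronic acid to a chromone (Hayashi–Miyaura type) should set C2 by catalyst control, the aryl–Rh species adding to one enantioface of C2; the base-free medium avoids retro-oxa-Michael opening and the aryl bromide is inert to Rh(I).

Step 5
Reactants: 7 4-[(2R)-6-bromo-8-methoxy-4-oxochroman-2-yl]-2-methoxyphenyl pivalate
Product: 10 methyl (2R,3R)-5-bromo-7-methoxy-2-[3-methoxy-4-(pivaloyloxy)phenyl]-2,3-dihydro-1-benzofuran-3-carboxylate, via enol ether 8 (not isolated), via C3-iodanyl ketal 9 (not isolated)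
Conditions: PhI(OAc)2, conc. H2SO4 (cat.), HC(OMe)3, rt; aq. NaHCO3 work-up
Reagents that add atoms: trimethyl orthoformate COC(OC)OC; water O (work-up); (diacetoxyiodo)benzene CC(=O)OI(OC(C)=O)c1ccccc1 (atoms retained only in intermediate 9)
Why: Acid and HC(OMe)3 convert ketone 7 into the C4 dimethyl ketal and its enol ether 8, which attacks PhI(OAc)2 at C3 on the face anti to the C2 aryl group to give the trans C3-iodanyl ketal 9. The equatorial C3–I bond lies antiperiplanar to the C4–C4a bond, so the A-ring carbon C4a shifts from C4 to C3 as iodobenzene leaves, and the resulting dimethoxycarbenium ion is hydrolysed to the methyl ester on work-up. This is the known hypervalent-iodine oxidative ring contraction of flavanones to trans-2-aryl-2,3-dihydrobenzofuran-3-carboxylates (an oxidative 1,2-aryl shift of semipinacol type). The five-membered ring O1–C2–C3–C3a–C7a is closed by the new C3–C(aryl) bond through a bridged phenonium-like transition state (3-exo-tet attack of the ipso carbon, then cleavage of the old C4–C(aryl) bond), which takes C4 out of the ring as the ester carbon. C2 is untouched and keeps its R configuration, and C3 is set by substrate control, because anti addition of the iodane followed by inversion at C3 places the ester trans to the aryl group (2R,3R). The step needs migration of the A-ring carbon in preference to migration of the C2 aryl group, flavone formation and arene oxidation; the C4 ketal (which makes the shift end in a dioxocarbenium ion), the ring oxygen ortho to the migrating carbon and the electron-poor pivaloyloxy B ring (which also keeps the benzylic C2–O bond from ionising in acid) secure this.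

Step 6
Reactants: 10 methyl (2R,3R)-5-bromo-7-methoxy-2-[3-methoxy-4-(pivaloyloxy)phenyl]-2,3-dihydro-1-benzofuran-3-carboxylate
Product: 11 4-[(2R,3S)-5-bromo-3-(hydroxymethyl)-7-methoxy-2,3-dihydro-1-benzofuran-2-yl]-2-methoxyphenol
Conditions: DIBAL-H (excess), CH2Cl2, −78 to 0 °C; Rochelle salt work-up
Reagents that add atoms: none
Why: Hydride reduction of the methyl ester to the primary alcohol and reductive removal of the pivalate should occur in one operation; the non-basic low-temperature hydride avoids epimerisation or β-elimination at C3, whose descriptor changes from R to S only through CIP priorities.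

Step 7
Reactants: 11 4-[(2R,3S)-5-bromo-3-(hydroxymethyl)-7-methoxy-2,3-dihydro-1-benzofuran-2-yl]-2-methoxyphenol
Product: 12 [(2R,3S)-5-bromo-7-methoxy-2-{3-methoxy-4-[(3-methylbutanoyl)oxy]phenyl}-2,3-dihydro-1-benzofuran-3-yl]methyl 3-methylbutanoate
Conditions: i-PrCH2COCl (2.5 equiv), Et3N, DMAP (cat.), CH2Cl2, 0 °C to rt
Reagents that add atoms: 3-methylbutanoyl chloride CC(C)CC(Cl)=O
Why: DMAP-catalysed acylation of both hydroxyl groups installs the required primary isovalerate and, with the same reagent, a temporary aryl ester that masks the phenol during the coupling.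

Step 8
Reactants: 12 [(2R,3S)-5-bromo-7-methoxy-2-{3-methoxy-4-[(3-methylbutanoyl)oxy]phenyl}-2,3-dihydro-1-benzofuran-3-yl]methyl 3-methylbutanoate
Product: 14 [(2R,3S)-7-methoxy-2-{3-methoxy-4-[(3-methylbutanoyl)oxy]phenyl}-5-[(E)-3-oxoprop-1-en-1-yl]-2,3-dihydro-1-benzofuran-3-yl]methyl 3-methylbutanoate, via diethyl acetal 13 (not isolated)
Conditions: Pd(OAc)2 (cat.), n-Bu4NOAc, K2CO3, KCl, DMF, 90 °C; then 2 M HCl, rt
Reagents that add atoms: acrolein diethyl acetal C=CC(OCC)OCC; water O
Why: Phosphine-free Heck reaction (Jeffery-type conditions) of the aryl bromide with acrolein diethyl acetal should give the E alkene by syn β-hydride elimination, the acetate/carbonate medium steering elimination away from the acetal carbon, and the acidic work-up unmasks the aldehyde.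

Step 9
Reactants: 14 [(2R,3S)-7-methoxy-2-{3-methoxy-4-[(3-methylbutanoyl)oxy]phenyl}-5-[(E)-3-oxoprop-1-en-1-yl]-2,3-dihydro-1-benzofuran-3-yl]methyl 3-methylbutanoate
Product: 15 [(2R,3S)-2-(4-hydroxy-3-methoxyphenyl)-7-methoxy-5-[(E)-3-oxoprop-1-en-1-yl]-2,3-dihydro-1-benzofuran-3-yl]methyl 3-methylbutanoate
Conditions: K2CO3 (cat.), MeOH/CH2Cl2, 0 °C
Reagents that add atoms: none
Why: Chemoselective methanolysis should cleave the phenolic ester (aryloxide leaving group) much faster than the primary alkyl ester, and the liberated phenol buffers the medium so that the alkyl isovalerate and the enal are left intact.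

**Compound list**

1 | 1-(2-hydroxy-3-methoxyphenyl)ethan-1-one | CC(=O)c1cccc(OC)c1O | starting material
2 | 1-(5-bromo-2-hydroxy-3-methoxyphenyl)ethan-1-one | CC(=O)c1cc(Br)cc(OC)c1O | intermediate
3 | (E)-1-(5-bromo-2-hydroxy-3-methoxyphenyl)-3-(dimethylamino)prop-2-en-1-one | CN(C)/C=C/C(=O)c1cc(Br)cc(OC)c1O | intermediate
4 | 6-bromo-8-methoxy-4H-chromen-4-one | COc1cc(Br)cc2c1occc2=O | intermediate
5 | (4-hydroxy-3-methoxyphenyl)boronic acid | COc1cc(B(O)O)ccc1O | starting material
6 | [3-methoxy-4-(pivaloyloxy)phenyl]boronic acid | COc1cc(B(O)O)ccc1OC(=O)C(C)(C)C | intermediate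
7 | 4-[(2R)-6-bromo-8-methoxy-4-oxochroman-2-yl]-2-methoxyphenyl pivalate | COc1cc([C@@H]2Oc3c(OC)cc(Br)cc3C(=O)C2)ccc1OC(=O)C(C)(C)C | intermediate
8 | 4-[(2R)-6-bromo-4,8-dimethoxy-2H-chromen-2-yl]-2-methoxyphenyl pivalate | COc1cc([C@@H]2Oc3c(OC)cc(Br)cc3C(OC)=C2)ccc1OC(=O)C(C)(C)C | intermediate
9 | 4-[(2S,3S)-3-[acetoxy(phenyl)-λ3-iodanyl]-6-bromo-4,4,8-trimethoxychroman-2-yl]-2-methoxyphenyl pivalate (2,3-trans) | COc1cc([C@@H]2Oc3c(OC)cc(Br)cc3C(OC)(OC)[C@H]2I(OC(C)=O)c2ccccc2)ccc1OC(=O)C(C)(C)C | intermediate
10 | methyl (2R,3R)-5-bromo-7-methoxy-2-[3-methoxy-4-(pivaloyloxy)phenyl]-2,3-dihydro-1-benzofuran-3-carboxylate | COc1cc([C@@H]2Oc3c(OC)cc(Br)cc3[C@H]2C(=O)OC)ccc1OC(=O)C(C)(C)C | intermediate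
11 | 4-[(2R,3S)-5-bromo-3-(hydroxymethyl)-7-methoxy-2,3-dihydro-1-benzofuran-2-yl]-2-methoxyphenol | COc1cc([C@@H]2Oc3c(OC)cc(Br)cc3[C@H]2CO)ccc1O | intermediate
12 | [(2R,3S)-5-bromo-7-methoxy-2-{3-methoxy-4-[(3-methylbutanoyl)oxy]phenyl}-2,3-dihydro-1-benzofuran-3-yl]methyl 3-methylbutanoate | COc1cc([C@@H]2Oc3c(OC)cc(Br)cc3[C@H]2COC(=O)CC(C)C)ccc1OC(=O)CC(C)C | intermediate
13 | [(2R,3S)-5-[(E)-3,3-diethoxyprop-1-en-1-yl]-7-methoxy-2-{3-methoxy-4-[(3-methylbutanoyl)oxy]phenyl}-2,3-dihydro-1-benzofuran-3-yl]methyl 3-methylbutanoate | COc1cc([C@@H]2Oc3c(OC)cc(/C=C/C(OCC)OCC)cc3[C@H]2COC(=O)CC(C)C)ccc1OC(=O)CC(C)C | intermediate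
14 | [(2R,3S)-7-methoxy-2-{3-methoxy-4-[(3-methylbutanoyl)oxy]phenyl}-5-[(E)-3-oxoprop-1-en-1-yl]-2,3-dihydro-1-benzofuran-3-yl]methyl 3-methylbutanoate | COc1cc([C@@H]2Oc3c(OC)cc(/C=C/C=O)cc3[C@H]2COC(=O)CC(C)C)ccc1OC(=O)CC(C)C | intermediate
15 | [(2R,3S)-2-(4-hydroxy-3-methoxyphenyl)-7-methoxy-5-[(E)-3-oxoprop-1-en-1-yl]-2,3-dihydro-1-benzofuran-3-yl]methyl 3-methylbutanoate | COc1cc([C@@H]2Oc3c(OC)cc(/C=C/C=O)cc3[C@H]2COC(=O)CC(C)C)ccc1O | target

**Step count**

Total steps: 9. Longest linear sequence: 8 (steps 1, 2, 4, 5, 6, 7, 8, 9 from compound 1); step 3 prepares the boronic acid branch.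

**Steps most likely to fail, with fallbacks**

Step 5. The iodanyl intermediate may be diverted into dehydrogenation to the flavone or migration of the C2 aryl group, the iodine(III) reagent may attack the methoxyarenes, or the acid may ionise the benzylic C2–O bond and erode the enantiomeric purity. The fallback keeps the ring contraction but uses a halohydrin semipinacol rearrangement without iodine(III). It sets out from 7: reduction with NaBH4 (MeOH/THF, 0 °C) should give 4-[(2R,4R)-6-bromo-4-hydroxy-8-methoxychroman-2-yl]-2-methoxyphenyl pivalate F1. Mild dehydration (Burgess reagent, or cat. TsOH in toluene at 50 °C, in the dark) should give 4-[(2R)-6-bromo-8-methoxy-2H-chromen-2-yl]-2-methoxyphenyl pivalate F2. NBS in aqueous THF at 0 °C should add anti to the C2 aryl group and give the all-trans bromohydrin 4-[(2S,3R,4S)-3,6-dibromo-4-hydroxy-8-methoxychroman-2-yl]-2-methoxyphenyl pivalate F3. AgBF4 in CH2Cl2 should then trigger the 1,2-shift of the A-ring carbon antiperiplanar to the equatorial C3–Br bond, giving 4-[(2R,3R)-5-bromo-3-formyl-7-methoxy-2,3-dihydro-1-benzofuran-2-yl]-2-methoxyphenyl pivalate F4. Excess DIBAL-H at −78 °C reduces the aldehyde and removes the pivalate, which returns the route at 11.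

Step 4. Carbometalation of the weakly electrophilic chromone may be slower than protodeboronation of the boronic acid, and retro-oxa-Michael opening of the product may erode the enantiomeric excess. The fallback replaces the metal-catalysed arylation by an organocatalytic oxa-Michael ring closure and sets out from 2. C-acylation of the dianion of 2 (LiHMDS, THF, −78 °C) with di-tert-butyl dicarbonate should give tert-butyl 3-(5-bromo-2-hydroxy-3-methoxyphenyl)-3-oxopropanoate F5. Vanillin is pivaloylated (PivCl, Et3N, CH2Cl2) to 4-formyl-2-methoxyphenyl pivalate F6. Knoevenagel condensation of F5 with F6 (piperidinium acetate, toluene, molecular sieves) should give tert-butyl 2-(5-bromo-2-hydroxy-3-methoxybenzoyl)-3-[3-methoxy-4-(pivaloyloxy)phenyl]prop-2-enoate F7 as an E/Z mixture. A cinchona-derived bifunctional thiourea (the pseudo-enantiomer that gives the 2R series, toluene, −25 °C) should cyclise both alkene isomers to tert-butyl (2R)-6-bromo-8-methoxy-2-[3-methoxy-4-(pivaloyloxy)phenyl]-4-oxochroman-3-carboxylate F8. TsOH in toluene at 80 °C removes the tert-butyl ester with decarboxylation, which returns the route at 7.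

Step 8. Oxidative addition into the electron-rich aryl bromide may be slow, β-hydride elimination may occur toward the acetal carbon and give the saturated ester, and the aryl ester may be lost under hot carbonate. The fallback replaces the Heck reaction by a Suzuki–Miyaura coupling with a preformed E-alkenylboron reagent, so that regiochemistry and alkene geometry are fixed in the reagent. It sets out from 12: coupling with (E)-2-(3,3-diethoxyprop-1-en-1-yl)-4,4,5,5-tetramethyl-1,3,2-dioxaborolane (Pd(dppf)Cl2, anhydrous CsF, dioxane, 80 °C) should give acetal 13, and hydrolysis with 2 M HCl returns the route at 14.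

**Further compounds**

F1 | step 5 | 4-[(2R,4R)-6-bromo-4-hydroxy-8-methoxychroman-2-yl]-2-methoxyphenyl pivalate | COc1cc([C@@H]2Oc3c(OC)cc(Br)cc3[C@H](O)C2)ccc1OC(=O)C(C)(C)C
F2 | step 5 | 4-[(2R)-6-bromo-8-methoxy-2H-chromen-2-yl]-2-methoxyphenyl pivalate | COc1cc([C@@H]2Oc3c(OC)cc(Br)cc3C=C2)ccc1OC(=O)C(C)(C)C
F3 | step 5 | 4-[(2S,3R,4S)-3,6-dibromo-4-hydroxy-8-methoxychroman-2-yl]-2-methoxyphenyl pivalate | COc1cc([C@@H]2Oc3c(OC)cc(Br)cc3[C@H](O)[C@H]2Br)ccc1OC(=O)C(C)(C)C
F4 | step 5 | 4-[(2R,3R)-5-bromo-3-formyl-7-methoxy-2,3-dihydro-1-benzofuran-2-yl]-2-methoxyphenyl pivalate | COc1cc([C@@H]2Oc3c(OC)cc(Br)cc3[C@H]2C=O)ccc1OC(=O)C(C)(C)C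
F5 | step 4 | tert-butyl 3-(5-bromo-2-hydroxy-3-methoxyphenyl)-3-oxopropanoate | CC(C)(C)OC(=O)CC(=O)c1cc(Br)cc(OC)c1O
F6 | step 4 | 4-formyl-2-methoxyphenyl pivalate | COc1cc(C=O)ccc1OC(=O)C(C)(C)C
F7 | step 4 | tert-butyl 2-(5-bromo-2-hydroxy-3-methoxybenzoyl)-3-[3-methoxy-4-(pivaloyloxy)phenyl]prop-2-enoate (E/Z mixture) | CC(C)(C)OC(=O)C(=Cc1ccc(OC(=O)C(C)(C)C)c(OC)c1)C(=O)c1cc(Br)cc(OC)c1O
F8 | step 4 | tert-butyl (2R)-6-bromo-8-methoxy-2-[3-methoxy-4-(pivaloyloxy)phenyl]-4-oxochroman-3-carboxylate | COc1cc([C@@H]2Oc3c(OC)cc(Br)cc3C(=O)C2C(=O)OC(C)(C)C)ccc1OC(=O)C(C)(C)C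
F0 | step 8 | none | none
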